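## Analysis of the target

The target is a flavone: ring A is fused to the pyranone ring C as a chromen-4-one, and ring B is an aryl group on C2. It has no stereocentre and no stereogenic double bond, so the whole problem is one of regiochemistry. Ring A is fully differentiated, with a free hydroxyl at C5 that is hydrogen-bonded to the C4 carbonyl, a methyl ether at C7, and a 3-methylbut-2-enyl (prenyl) group at C8 between O7 and O1; C6 is unsubstituted. Ring B is a resorcinol whose oxygen ortho to C1' (C2') is methylated while the oxygen para to C1' (C4') is free, so two phenolic oxygens of similar reactivity must end up differently substituted. The sensitive parts are the trisubstituted alkene of the prenyl group (strong acid, electrophiles, hydrogenation, allylic oxidants), the electrophilic C2 of the pyranone (alkoxide, hydride) and the two free phenols. The difficulty lies in two placements: prenyl at C8 and not C6, and methyl on O2' and not O4'. The strategy rests on ring B: C2' with its methoxy group, C3', and C4' with its free hydroxyl are the imprint of a 1,1-dimethoxy-3-silyloxybutadiene that has added across an alkyne on C2, so the oxygen pattern of ring B is written into the diene and needs no protecting group.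

## Retrosynthetic reasoning

**Ring B (C1'–C2' and C5'–C6').** The target 20 is cut inside ring B, into the 2-ethynylchromone 13 and the ketene acetal diene 16. Cutting the C2–C1' bond instead would demand a preformed ring B with O4' protected and O2' methylated, and a deprotection at the end. Cutting inside the ring lets the ketal carbon of 16 become C2' (one methoxy kept, one lost as methanol) and the silyloxy carbon become C4' (free hydroxyl after work-up). The forward reaction must join the CH2 terminus of 16 to the terminal alkyne carbon of 13 and the ketal carbon to the internal alkyne carbon, then aromatise.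

**Diene 16.** The silyl enol ether O–Si bond is cut to give the acyl ketene acetal 15, and the C–C bond between its carbonyl carbon and the ketene acetal carbon is cut to give 1,1-dimethoxyethene 14. Both forward steps are simple (C-acylation, then kinetic enolisation and O-silylation), and 16 is made just before use.

**Alkyne of 13.** The triple bond is traced back to the aldehyde 11 by a one-carbon diazophosphonate homologation. A cross-coupling at C2 is not chosen because a 2-halo- or 2-sulfonyloxychromone is not readily available. Aldehyde 11 comes from the alcohol 10 and this from the ester 9, so the C2 carbon stays at the robust ester oxidation level until the harsher steps are past.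

**Prenyl group at C8 (C8–CH2).** The C8–C bond of 9 is cut by a Claisen–Cope sequence, which leads to the 5-O-prenyl ether 6, and the O–C bond of 6 leads to the phenol 4 and prenyl bromide 5. The rearrangement is placed on the chromone and not on the acetophenone because O1 is then already fixed: the position para to O5 can only be C8, and the hydroxyl that the rearrangement regenerates is the 5-OH of the target. On the symmetric acetophenone the same shift would leave two free hydroxyls and an ambiguous ring closure.

**Ring C (C2–C3 and O1–C2).** The chromone ester 4 is cut into the acetophenone 1 and diethyl oxalate 2: a Claisen condensation makes the C2–C3 bond and acid closes O1–C2. Because 1 has a mirror plane through C1' and C4', both hydroxyls give the same chromone.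

## Alternatives that were turned down

**Alternative 1: Parham-type closure of ring C.**
- Disconnection: the C4–C4a bond, leading back to methyl (Z)-3-[2-iodo-5-methoxy-3-(3-methylbut-2-enyloxy)phenoxy]-3-[2-methoxy-4-(methoxymethoxy)phenyl]prop-2-enoate A1.
- Forward key step: iodine–magnesium exchange on A1 with i-PrMgCl·LiCl, then attack of the aryl carbanion on the ester, should give 7-methoxy-2-[2-methoxy-4-(methoxymethoxy)phenyl]-5-(3-methylbut-2-enyloxy)chromen-4-one A2.
- For: the ring closes at low temperature without acid, the chromone regiochemistry is unambiguous, and ring B arrives finished from a simple arene, which removes all doubt about building it. On that point it is stronger than the chosen route.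
- Against: the exchange takes place on an electron-rich iodide with two ortho oxygens, and the acceptor is a β-aryloxyacrylate, a vinylogous carbonate of low electrophilicity. The acrylate needs Z geometry, and the iodophenol half needs a desymmetrising mono-prenylation. After A2, the Claisen–Cope shift and removal of the methoxymethyl group still follow, so the C8/C6 question is met late, on the complete flavone.
- Comparison: the overall length is similar. The chosen route offers an unprotected ring B and settles the prenyl position early on a cheap chromone ester.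

**Alternative 2: biomimetic Claisen folding.**
- Disconnection: the C4a–C5 bond of ring A, leading back to the pyranone keto ester methyl 4-{6-[2-methoxy-4-(methoxymethoxy)phenyl]-4-oxopyran-2-yl}-7-methyl-3-oxooct-6-enoate A3.
- Forward key step: Mg(OMe)2 should form the extended enolate, C4a attacks the ester, and aromatisation gives 5,7-dihydroxy-2-[2-methoxy-4-(methoxymethoxy)phenyl]-8-(3-methylbut-2-enyl)chromen-4-one A4.
- For: the prenyl group sits on the chain carbon that becomes C8, so no C6/C8 ambiguity can arise. On this point it is stronger than the chosen route, which relies on a sigmatropic relay.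
- Against: A3 is a poly-carbonyl compound with several enolisable sites, and its assembly from a pyranone and a prenylated β-keto ester is long. Competing modes (lactonisation through an enol oxygen, aldol closure, retro-Claisen cleavage) are plausible. A4 still needs selective 7-O-methylation and removal of the methoxymethyl group.
- Comparison: the chosen route buys ring A as a commercial arene and spends its risk on ring B, where the diene supplies the oxygen pattern without a protecting group.

**Alternative 3: three-component carbonylative annulation.**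
- Disconnection: C4a–C4, C4–C3 and O1–C2, leading back to 2-iodo-5-methoxybenzene-1,3-diol A5, carbon monoxide and 1-ethynyl-2-methoxy-4-(methoxymethoxy)benzene A6.
- Forward key step: PdCl2(PPh3)2 in Et2NH under CO should give 5-hydroxy-7-methoxy-2-[2-methoxy-4-(methoxymethoxy)phenyl]chromen-4-one A7 through an alkynone that closes by 6-endo attack of a phenol.
- For: it is highly convergent, the symmetry of A5 removes any regiochemical question in ring C, and the reaction class is established. In step economy and precedent it is at least as strong as the chosen route, and probably shorter.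
- Against: A5 is an electron-rich, doubly ortho-substituted iodide, so oxidative addition should be slow and loss of iodine may compete; 5-exo closure to an aurone competes with flavone formation. A6 has to be made and protected. After A7 come O-prenylation, the Claisen–Cope shift on the full flavone and deprotection.
- Comparison: the chosen route offers no protecting group on ring B, an end game in which the key step delivers the natural product itself, and the prenyl shift on an early intermediate.

Key step: step 9

Assumption: the chelated 5-hydroxyl of 13 could protonate the acid-labile ketene acetal diene, so it is masked in the flask as a trimethylsilyl ether that falls off in the same work-up; precursor and product of the key step are unchanged.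

## Route

Step 1
Reactants: 1 1-(2,6-dihydroxy-4-methoxyphenyl)ethanone; 2 diethyl oxalate
Product: 4 ethyl 5-hydroxy-7-methoxy-4-oxochromene-2-carboxylate, via diketo ester 3 (not isolated)
Conditions: NaOEt, EtOH, reflux; then HCl, EtOH, reflux
Reagents that add atoms: none
Why: Claisen condensation of the methyl ketone enolate with the oxalate gives the 2,4-diketo ester 3; acid then closes the pyranone by attack of a phenol on the C2 ketone and dehydration (chromone-2-carboxylate synthesis). The mirror symmetry of 1 makes both hydroxyls equivalent, so one chromone results.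

Step 2
Reactants: 4 ethyl 5-hydroxy-7-methoxy-4-oxochromene-2-carboxylate; 5 1-bromo-3-methylbut-2-ene (prenyl bromide)
Product: 6 ethyl 7-methoxy-5-(3-methylbut-2-enyloxy)-4-oxochromene-2-carboxylate
Conditions: K2CO3, acetone, reflux
Reagents that add atoms: none
Why: Williamson ether synthesis; the 5-OH is the only acidic site and its phenoxide displaces the primary allylic bromide by SN2 at the unsubstituted carbon.

Step 3
Reactants: 6 ethyl 7-methoxy-5-(3-methylbut-2-enyloxy)-4-oxochromene-2-carboxylate
Product: 9 ethyl 5-hydroxy-7-methoxy-8-(3-methylbut-2-enyl)-4-oxochromene-2-carboxylate, via ortho-dienone 7 (not isolated), via para-dienone 8 (not isolated)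
Conditions: Eu(fod)3 (cat.; fod = 6,6,7,7,8,8,8-heptafluoro-2,2-dimethyloctane-3,5-dionate), NaHCO3, PhCl, 85 °C
Reagents that add atoms: none
Why: Aromatic Claisen rearrangement followed by Cope rearrangement (para-Claisen–Cope), accelerated by chelation of the trivalent europium to O5 and the C4 carbonyl. The [3,3] shift places a 1,1-dimethylallyl group at C6 in the crowded dienone 7, a second [3,3] shift relays it to C8 with the linear prenyl restored (8), and enolisation gives the 5-phenol.

Step 4
Reactants: 9 ethyl 5-hydroxy-7-methoxy-8-(3-methylbut-2-enyl)-4-oxochromene-2-carboxylate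
Product: 10 5-hydroxy-2-(hydroxymethyl)-7-methoxy-8-(3-methylbut-2-enyl)chromen-4-one
Conditions: NaBH4, MeOH/THF, 0 °C
Reagents that add atoms: none
Why: Borohydride reduction of an activated ester; the ester on the electron-poor pyranone carbon is attacked faster than the vinylogous-ester C4 carbonyl, which is further deactivated as its 5-phenoxide chelate. This selectivity is known for chromone-2-carboxylates.

Step 5
Reactants: 10 5-hydroxy-2-(hydroxymethyl)-7-methoxy-8-(3-methylbut-2-enyl)chromen-4-one
Product: 11 5-hydroxy-7-methoxy-8-(3-methylbut-2-enyl)-4-oxochromene-2-carbaldehyde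
Conditions: activated MnO2, CH2Cl2, rt
Reagents that add atoms: none
Why: MnO2 oxidation of an allylic-type alcohol (the CH2OH sits on the C2=C3 double bond); the chelated phenol, the prenyl alkene and the pyranone are not touched, and there is no over-oxidation to the acid.

Step 6
Reactants: 11 5-hydroxy-7-methoxy-8-(3-methylbut-2-enyl)-4-oxochromene-2-carbaldehyde
Product: 13 2-ethynyl-5-hydroxy-7-methoxy-8-(3-methylbut-2-enyl)chromen-4-one, via diazoalkene 12 (not isolated)
Conditions: dimethyl (1-diazo-2-oxopropyl)phosphonate, K2CO3, MeOH, 0 °C to rt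
Reagents that add atoms: dimethyl (1-diazo-2-oxopropyl)phosphonate, CC(=O)C(=[N+]=[N-])P(=O)(OC)OC
Why: Ohira–Bestmann variant of the Seyferth–Gilbert homologation: methanolysis frees the diazomethylphosphonate anion, which adds to the aldehyde and eliminates phosphate to give the diazoalkene 12. Loss of N2 and a 1,2-hydrogen shift give the terminal alkyne under conditions mild enough for the pyranone.

Step 7
Reactants: 14 1,1-dimethoxyethene
Product: 15 4,4-dimethoxybut-3-en-2-one
Conditions: AcCl, Et3N, Et2O, 0 °C to rt
Reagents that add atoms: acetyl chloride, CC(=O)Cl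
Why: C-acylation of a ketene acetal: the nucleophilic CH2 carbon attacks the acid chloride, and Et3N removes the proton from the dialkoxycarbenium intermediate before chloride can demethylate it.

Step 8
Reactants: 15 4,4-dimethoxybut-3-en-2-one
Product: 16 1,1-dimethoxy-3-(trimethylsilyloxy)buta-1,3-diene
Conditions: LiN(i-Pr)2 (LDA), THF, −78 °C; then Me3SiCl
Reagents that add atoms: chlorotrimethylsilane, C[Si](C)(C)Cl
Why: Kinetic deprotonation of the methyl ketone (its only enolisable position) and O-silylation of the enolate give the 2-silyloxydiene; it is distilled and used at once.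

Step 9
Reactants: 13 2-ethynyl-5-hydroxy-7-methoxy-8-(3-methylbut-2-enyl)chromen-4-one; 16 1,1-dimethoxy-3-(trimethylsilyloxy)buta-1,3-diene
Product: 20 target, via silyl ether 17 (not isolated), via cycloadduct 18 (not isolated), via bis-silyl ether 19 (not isolated)
Conditions: N,O-bis(trimethylsilyl)acetamide (BSA), PhMe, 80 °C; then 16 (3 equiv), 110 °C, sealed tube; then 1 M HCl, THF, rt
Reagents that add atoms: none
Why: Proposed new method: the closest known reaction type is the Diels–Alder reaction and aromatisation of 1,1-dialkoxy-3-silyloxybutadienes with ynones and ynoates to give resorcinol monoethers, whereas here the alkyne is activated only vinylogously through C2=C3–C4=O of the pyranone. The diene HOMO is largest at its CH2 terminus and the LUMO of the enynone is largest at the terminal alkyne carbon, so C5'–C6' should form first (in a concerted asynchronous transition state, or as a 1,6-addition that leaves an allenyl enolate and a dimethoxycarbenium ion) and C1'–C2' then closes ring B as a six-membered ring in the [4+2] mode. The adduct 18 is a cyclohexa-1,4-diene with the ketal at C2' and a CH2 at C5'; 1,4-loss of methanol at 110 °C is driven by aromatisation and gives 19, with the remaining methoxy on C2' and the silyloxy group on C4'. Dilute acid then cleaves both aryl silyl ethers. No stereocentre is formed. The step needs the stated orientation, which the matching polarisation of both partners secures, and site selectivity for the alkyne over the tetrasubstituted C2=C3 bond and the unactivated prenyl alkene, which sterics and electron demand secure. The prenyl group is flanked by OMe-7 and O1 and has no free ortho hydroxyl, so the acidic work-up cannot close a chroman.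

## Compound list

1 | 1-(2,6-dihydroxy-4-methoxyphenyl)ethanone (2',6'-dihydroxy-4'-methoxyacetophenone) | CC(=O)c1c(O)cc(OC)cc1O | starting material
2 | diethyl oxalate | CCOC(=O)C(=O)OCC | starting material
3 | ethyl 4-(2,6-dihydroxy-4-methoxyphenyl)-2,4-dioxobutanoate | CCOC(=O)C(=O)CC(=O)c1c(O)cc(OC)cc1O | intermediate (not isolated)
4 | ethyl 5-hydroxy-7-methoxy-4-oxochromene-2-carboxylate | CCOC(=O)c1cc(=O)c2c(O)cc(OC)cc2o1 | intermediate
5 | 1-bromo-3-methylbut-2-ene (prenyl bromide) | CC(C)=CCBr | starting material
6 | ethyl 7-methoxy-5-(3-methylbut-2-enyloxy)-4-oxochromene-2-carboxylate | CCOC(=O)c1cc(=O)c2c(OCC=C(C)C)cc(OC)cc2o1 | intermediate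
7 | ethyl 7-methoxy-6-(2-methylbut-3-en-2-yl)-4,5-dioxo-5,6-dihydro-4H-chromene-2-carboxylate (racemic) | CCOC(=O)C1=CC(=O)C2=C(O1)C=C(OC)C(C(C)(C)C=C)C2=O | intermediate (not isolated)
8 | ethyl 7-methoxy-8-(3-methylbut-2-enyl)-4,5-dioxo-5,8-dihydro-4H-chromene-2-carboxylate (racemic) | CCOC(=O)C1=CC(=O)C2=C(O1)C(CC=C(C)C)C(OC)=CC2=O | intermediate (not isolated)
9 | ethyl 5-hydroxy-7-methoxy-8-(3-methylbut-2-enyl)-4-oxochromene-2-carboxylate | CCOC(=O)c1cc(=O)c2c(O)cc(OC)c(CC=C(C)C)c2o1 | intermediate
10 | 5-hydroxy-2-(hydroxymethyl)-7-methoxy-8-(3-methylbut-2-enyl)chromen-4-one | OCc1cc(=O)c2c(O)cc(OC)c(CC=C(C)C)c2o1 | intermediate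
11 | 5-hydroxy-7-methoxy-8-(3-methylbut-2-enyl)-4-oxochromene-2-carbaldehyde | O=Cc1cc(=O)c2c(O)cc(OC)c(CC=C(C)C)c2o1 | intermediate
12 | 2-(2-diazoethenyl)-5-hydroxy-7-methoxy-8-(3-methylbut-2-enyl)chromen-4-one | [N-]=[N+]=C=Cc1cc(=O)c2c(O)cc(OC)c(CC=C(C)C)c2o1 | intermediate (not isolated)
13 | 2-ethynyl-5-hydroxy-7-methoxy-8-(3-methylbut-2-enyl)chromen-4-one | C#Cc1cc(=O)c2c(O)cc(OC)c(CC=C(C)C)c2o1 | intermediate
14 | 1,1-dimethoxyethene | C=C(OC)OC | starting material
15 | 4,4-dimethoxybut-3-en-2-one | COC(OC)=CC(C)=O | intermediate
16 | 1,1-dimethoxy-3-(trimethylsilyloxy)buta-1,3-diene | COC(OC)=CC(=C)O[Si](C)(C)C | intermediate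
17 | 2-ethynyl-7-methoxy-8-(3-methylbut-2-enyl)-5-(trimethylsilyloxy)chromen-4-one | C#Cc1cc(=O)c2c(O[Si](C)(C)C)cc(OC)c(CC=C(C)C)c2o1 | intermediate (not isolated)
18 | 2-[6,6-dimethoxy-4-(trimethylsilyloxy)cyclohexa-1,4-dien-1-yl]-7-methoxy-8-(3-methylbut-2-enyl)-5-(trimethylsilyloxy)chromen-4-one | COC1(OC)C=C(O[Si](C)(C)C)CC=C1c1cc(=O)c2c(O[Si](C)(C)C)cc(OC)c(CC=C(C)C)c2o1 | intermediate (not isolated)
19 | 7-methoxy-2-[2-methoxy-4-(trimethylsilyloxy)phenyl]-8-(3-methylbut-2-enyl)-5-(trimethylsilyloxy)chromen-4-one | COc1cc(O[Si](C)(C)C)ccc1-c1cc(=O)c2c(O[Si](C)(C)C)cc(OC)c(CC=C(C)C)c2o1 | intermediate (not isolated)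
20 | 5-hydroxy-2-(4-hydroxy-2-methoxyphenyl)-7-methoxy-8-(3-methylbut-2-enyl)chromen-4-one | COc1cc(O)ccc1-c1cc(=O)c2c(O)cc(OC)c(CC=C(C)C)c2o1 | target

## Step count and least certain steps

Total step count: 9. Longest linear sequence: 7 (steps 1 to 6 and step 9); the diene branch is steps 7 and 8.

**Step 9 (key step).**
- What may go wrong: the alkyne is activated only through the pyranone double bond, so the cycloaddition may be slower than thermal decay or protonation of the diene. Hydrolysis of the ketal before methanol is lost would also strip the C2' methyl ether.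
- Fallback by known chemistry, from 1 back to 20: the ring B aldehyde 2-methoxy-4-(methoxymethoxy)benzaldehyde F1 is made from commercial 4-hydroxy-2-methoxybenzaldehyde with MOMCl and i-Pr2NEt. Claisen–Schmidt condensation of 1 with F1 (KOH, EtOH) should give (E)-1-(2,6-dihydroxy-4-methoxyphenyl)-3-[2-methoxy-4-(methoxymethoxy)phenyl]prop-2-en-1-one F2. Oxidative cyclisation (I2 cat., DMSO, 120 °C) should give 5-hydroxy-7-methoxy-2-[2-methoxy-4-(methoxymethoxy)phenyl]chromen-4-one F3. O-Prenylation with 5 (K2CO3, acetone) should give 7-methoxy-2-[2-methoxy-4-(methoxymethoxy)phenyl]-5-(3-methylbut-2-enyloxy)chromen-4-one F4. The Claisen–Cope shift under the conditions of step 3 should give 5-hydroxy-7-methoxy-2-[2-methoxy-4-(methoxymethoxy)phenyl]-8-(3-methylbut-2-enyl)chromen-4-one F5, and HCl in MeOH removes the acetal to give 20.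

**Step 3.**
- What may go wrong: enolisation of the ortho-dienone before the Cope shift would leave the reversed prenyl group at C6.
- Fallback, from 4 back to 9: methylation (MeI, K2CO3) should give ethyl 5,7-dimethoxy-4-oxochromene-2-carboxylate F6. Iodination (N-iodosuccinimide, CF3CO2H cat., MeCN) is expected at C8 once O5 is an ether and should give ethyl 8-iodo-5,7-dimethoxy-4-oxochromene-2-carboxylate F7. Stille coupling with tributyl(3-methylbut-2-enyl)stannane (Pd(PPh3)4, DMF, 90 °C) should give ethyl 5,7-dimethoxy-8-(3-methylbut-2-enyl)-4-oxochromene-2-carboxylate F8. Selective cleavage of the peri methyl ether (BCl3, CH2Cl2, −78 °C) returns 9.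

**Step 6.**
- What may go wrong: conjugate addition of methoxide to C2 of the aldehyde or to the enynone product, with ring opening of the pyranone.
- Fallback, from 11 back to 13: Wittig reaction with the ylide from (bromomethyl)triphenylphosphonium bromide and KOt-Bu (THF, −78 °C) should give (Z)-2-(2-bromoethenyl)-5-hydroxy-7-methoxy-8-(3-methylbut-2-enyl)chromen-4-one F9, and anti-elimination of HBr with Bu4NF in DMF gives 13 without methanolic base.

**Step 4.**
- What may go wrong: hydride addition to C2 or C4 of the pyranone in competition with the ester.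
- Fallback, from 9 back to 10: hydrolysis (LiOH, THF/H2O, 0 °C) should give 5-hydroxy-7-methoxy-8-(3-methylbut-2-enyl)-4-oxochromene-2-carboxylic acid F10. Activation with isobutyl chloroformate and N-methylmorpholine (THF, −15 °C) gives the mixed anhydride isobutoxycarbonyl 5-hydroxy-7-methoxy-8-(3-methylbut-2-enyl)-4-oxochromene-2-carboxylate F11, which NaBH4 reduces within minutes at −15 °C to 10.

## Further compounds

F1 | step 9 | 2-methoxy-4-(methoxymethoxy)benzaldehyde | COCOc1ccc(C=O)c(OC)c1
F2 | step 9 | (E)-1-(2,6-dihydroxy-4-methoxyphenyl)-3-[2-methoxy-4-(methoxymethoxy)phenyl]prop-2-en-1-one | COCOc1ccc(/C=C/C(=O)c2c(O)cc(OC)cc2O)c(OC)c1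
F3 | step 9 | 5-hydroxy-7-methoxy-2-[2-methoxy-4-(methoxymethoxy)phenyl]chromen-4-one | COCOc1ccc(-c2cc(=O)c3c(O)cc(OC)cc3o2)c(OC)c1
F4 | step 9 | 7-methoxy-2-[2-methoxy-4-(methoxymethoxy)phenyl]-5-(3-methylbut-2-enyloxy)chromen-4-one | COCOc1ccc(-c2cc(=O)c3c(OCC=C(C)C)cc(OC)cc3o2)c(OC)c1
F5 | step 9 | 5-hydroxy-7-methoxy-2-[2-methoxy-4-(methoxymethoxy)phenyl]-8-(3-methylbut-2-enyl)chromen-4-one | COCOc1ccc(-c2cc(=O)c3c(O)cc(OC)c(CC=C(C)C)c3o2)c(OC)c1
F6 | step 3 | ethyl 5,7-dimethoxy-4-oxochromene-2-carboxylate | CCOC(=O)c1cc(=O)c2c(OC)cc(OC)cc2o1
F7 | step 3 | ethyl 8-iodo-5,7-dimethoxy-4-oxochromene-2-carboxylate | CCOC(=O)c1cc(=O)c2c(OC)cc(OC)c(I)c2o1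
F8 | step 3 | ethyl 5,7-dimethoxy-8-(3-methylbut-2-enyl)-4-oxochromene-2-carboxylate | CCOC(=O)c1cc(=O)c2c(OC)cc(OC)c(CC=C(C)C)c2o1
F9 | step 6 | (Z)-2-(2-bromoethenyl)-5-hydroxy-7-methoxy-8-(3-methylbut-2-enyl)chromen-4-one | Br/C=C\c1cc(=O)c2c(O)cc(OC)c(CC=C(C)C)c2o1
F10 | step 4 | 5-hydroxy-7-methoxy-8-(3-methylbut-2-enyl)-4-oxochromene-2-carboxylic acid | OC(=O)c1cc(=O)c2c(O)cc(OC)c(CC=C(C)C)c2o1
F11 | step 4 | isobutoxycarbonyl 5-hydroxy-7-methoxy-8-(3-methylbut-2-enyl)-4-oxochromene-2-carboxylate (mixed anhydride) | CC(C)COC(=O)OC(=O)c1cc(=O)c2c(O)cc(OC)c(CC=C(C)C)c2o1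
A1 | alternative 1 | methyl (Z)-3-[2-iodo-5-methoxy-3-(3-methylbut-2-enyloxy)phenoxy]-3-[2-methoxy-4-(methoxymethoxy)phenyl]prop-2-enoate | COC(=O)/C=C(\Oc1cc(OC)cc(OCC=C(C)C)c1I)c1ccc(OCOC)cc1OC
A2 | alternative 1 | 7-methoxy-2-[2-methoxy-4-(methoxymethoxy)phenyl]-5-(3-methylbut-2-enyloxy)chromen-4-one | COCOc1ccc(-c2cc(=O)c3c(OCC=C(C)C)cc(OC)cc3o2)c(OC)c1
A3 | alternative 2 | methyl 4-{6-[2-methoxy-4-(methoxymethoxy)phenyl]-4-oxopyran-2-yl}-7-methyl-3-oxooct-6-enoate (racemic) | COC(=O)CC(=O)C(CC=C(C)C)c1cc(=O)cc(-c2ccc(OCOC)cc2OC)o1
A4 | alternative 2 | 5,7-dihydroxy-2-[2-methoxy-4-(methoxymethoxy)phenyl]-8-(3-methylbut-2-enyl)chromen-4-one | COCOc1ccc(-c2cc(=O)c3c(O)cc(O)c(CC=C(C)C)c3o2)c(OC)c1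
A5 | alternative 3 | 2-iodo-5-methoxybenzene-1,3-diol | COc1cc(O)c(I)c(O)c1
A6 | alternative 3 | 1-ethynyl-2-methoxy-4-(methoxymethoxy)benzene | C#Cc1ccc(OCOC)cc1OC
A7 | alternative 3 | 5-hydroxy-7-methoxy-2-[2-methoxy-4-(methoxymethoxy)phenyl]chromen-4-one | COCOc1ccc(-c2cc(=O)c3c(O)cc(OC)cc3o2)c(OC)c1
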